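**Retrosynthetic overview**
1. Target ⇐ desilylation and an inverting Mitsunobu angeloylation at C8 of a 10-membered hydroxy lactone (the 8-epi alcohol).
2. Key bond C7–C8 (closes the carbocycle, last ring): C7 of a 3-(bromomethyl)butenolide, normally the acceptor β-carbon of the unsaturated lactone, is made nucleophilic with CrCl2 (homoenolate-type donor) and attacks the C8 aldehyde carbon; the same step unveils the α-methylene lactone.
3. Butenolide (first ring) ⇐ ring-closing metathesis of the 2-(bromomethyl)acrylate of a C6 allylic alcohol, itself from catalytic asymmetric vinylation of a C6 aldehyde.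
4. Acyclic chain ⇐ boron aldol (C2–C3) between a lactic-acid-derived methyl ketone (quaternary C10 by Seebach alkylation) and (S)-2-methylpent-4-enal (Evans alkylation, C4).
5. Ring order: five-membered butenolide first, 10-membered carbocycle last.

Assumption: ring carbons carry germacrane locants (C1 ketone, C3 CHOH, C4 CHMe, C6 lactone O–CH, C7 ring-fusion CH, C8 CH–O–angeloyl, C10 C(Me)OAc; C11–C13 are the lactone α-carbon, carbonyl and exocyclic CH2).

**Route**

Step 1
Reactants: 1 (S)-lactic acid; 2 pivalaldehyde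
Product: 3 (2S,5S)-2-tert-butyl-5-methyl-1,3-dioxolan-4-one
Conditions: TsOH·H2O (cat.), H2SO4 (cat.), pentane, reflux, Dean–Stark; recrystallisation from pentane, −78 °C
Reagents that add atoms: none
Why: Acid-catalysed acetalisation (Seebach self-regeneration-of-stereocentres template); the cis acetal is favoured and crystallises, so the acetal centre is set relative to the lactate centre.

Step 2
Reactants: 3 (2S,5S)-2-tert-butyl-5-methyl-1,3-dioxolan-4-one; 4 allyl bromide
Product: 6 (2S,5R)-5-allyl-2-tert-butyl-5-methyl-1,3-dioxolan-4-one, via lithium (2S)-2-tert-butyl-5-methyl-1,3-dioxol-4-olate 5 (not isolated)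
Conditions: LiN(iPr)2, THF, −78 °C; then 4, −78 → −30 °C
Reagents that add atoms: none
Why: Seebach enolate alkylation; allyl bromide attacks the planar enolate anti to the tert-butyl group, giving the quaternary carbinol centre (future C10, R) with net retention.

Step 3
Reactants: 6 (2S,5R)-5-allyl-2-tert-butyl-5-methyl-1,3-dioxolan-4-one
Product: 7 (R)-3-hydroxy-3-methylhex-5-en-2-one
Conditions: MeLi (1.05 equiv), Et2O, −78 °C; AcOH quench at −78 °C, then H2O
Reagents that add atoms: methyllithium [Li]C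
Why: Single nucleophilic addition to the lactone-type carbonyl; the tetrahedral lithium hemiketal persists at −78 °C and collapses only on work-up with loss of pivalaldehyde, so the ketone never meets MeLi and C10 is untouched.

Step 4
Reactants: 7 (R)-3-hydroxy-3-methylhex-5-en-2-one
Product: 8 (R)-3-methyl-2-oxohex-5-en-3-yl acetate
Conditions: Ac2O, Et3N, DMAP (0.2 equiv), CH2Cl2, 40 °C
Reagents that add atoms: acetic anhydride CC(=O)OC(C)=O
Why: DMAP-catalysed acylation of the tertiary α-ketol installs the C10 acetate early, where nothing else competes.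

Step 5
Reactants: 8 (R)-3-methyl-2-oxohex-5-en-3-yl acetate
Product: 10 (R)-5,5-dimethoxy-3-methyl-2-oxopentan-3-yl acetate, via (R)-3-methyl-2,5-dioxopentan-3-yl acetate 9 (not isolated)
Conditions: O3, CH2Cl2, −78 °C; Me2S; then HC(OMe)3, MeOH, PPTS, rt
Reagents that add atoms: trimethyl orthoformate COC(OC)OC; methanol CO
Why: Ozonolysis with reductive work-up cleaves the terminal alkene, and the aldehyde (future C8) is acetalised selectively over the hindered ketone.

Step 6
Reactants: 11 (R)-4-benzyl-3-propionyloxazolidin-2-one; 4 allyl bromide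
Product: 13 (R)-4-benzyl-3-[(S)-2-methylpent-4-enoyl]oxazolidin-2-one, via sodium (Z)-1-[(R)-4-benzyl-2-oxooxazolidin-3-yl]prop-1-en-1-olate 12 (not isolated)
Conditions: NaN(SiMe3)2, THF, −78 °C; then 4, −78 → −40 °C
Reagents that add atoms: none
Why: Evans auxiliary alkylation; the chelated (Z)-enolate is attacked on the face opposite the benzyl group, setting the methyl-bearing centre (future C4, S).

Step 7
Reactants: 13 (R)-4-benzyl-3-[(S)-2-methylpent-4-enoyl]oxazolidin-2-one
Product: 14 (S)-2-methylpent-4-en-1-ol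
Conditions: LiBH4, Et2O, H2O (1 equiv), 0 °C
Reagents that add atoms: none
Why: Reductive cleavage of the imide releases the primary alcohol and the recoverable auxiliary without touching the stereocentre.

Step 8
Reactants: 14 (S)-2-methylpent-4-en-1-ol
Product: 15 (S)-2-methylpent-4-enal
Conditions: Dess–Martin periodinane, pyridine, CH2Cl2, 0 °C → rt; solution used at once
Reagents that add atoms: none
Why: Buffered Dess–Martin oxidation gives the α-methyl aldehyde without epimerisation.

Step 9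
Reactants: 10 (R)-5,5-dimethoxy-3-methyl-2-oxopentan-3-yl acetate; 15 (S)-2-methylpent-4-enal
Product: 17 (3R,6S,7S)-6-hydroxy-1,1-dimethoxy-3,7-dimethyl-4-oxodec-9-en-3-yl acetate, via diisopinocampheylboron enolate 16 (not isolated)
Conditions: (+)-Ipc2BCl, Et3N, Et2O, 0 °C; then 15, −78 → −20 °C; H2O2, MeOH, pH 7 buffer
Reagents that add atoms: none
Why: Paterson boron aldol; the ketone can enolise only toward its methyl group, and the (+)-Ipc2B enolate is expected to add to the si face of 15, which is also the Felkin–Anh face, setting C3 (S, 3,4-syn).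

Step 10
Reactants: 17 (3R,6S,7S)-6-hydroxy-1,1-dimethoxy-3,7-dimethyl-4-oxodec-9-en-3-yl acetate
Product: 18 (3R,6S,7S)-6-[(tert-butyldimethylsilyl)oxy]-1,1-dimethoxy-3,7-dimethyl-4-oxodec-9-en-3-yl acetate
Conditions: TBSCl, imidazole, DMF, rt
Reagents that add atoms: tert-butyldimethylsilyl chloride CC(C)(C)[Si](C)(C)Cl
Why: Standard silylation of the C3 hydroxyl; the chloride and imidazole conditions spare the dimethyl acetal.

Step 11
Reactants: 18 (3R,6S,7S)-6-[(tert-butyldimethylsilyl)oxy]-1,1-dimethoxy-3,7-dimethyl-4-oxodec-9-en-3-yl acetate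
Product: 19 (3R,6S,7S)-6-[(tert-butyldimethylsilyl)oxy]-1,1-dimethoxy-3,7-dimethyl-4,9-dioxononan-3-yl acetate
Conditions: O3, CH2Cl2, −78 °C; Me2S
Reagents that add atoms: ozone [O-][O+]=O
Why: Ozonolysis of the only alkene gives the C6 aldehyde.

Step 12
Reactants: 19 (3R,6S,7S)-6-[(tert-butyldimethylsilyl)oxy]-1,1-dimethoxy-3,7-dimethyl-4,9-dioxononan-3-yl acetate
Product: 20 (3R,6S,7S,9R)-6-[(tert-butyldimethylsilyl)oxy]-9-hydroxy-1,1-dimethoxy-3,7-dimethyl-4-oxoundec-10-en-3-yl acetate
Conditions: Zn(CH=CH2)2, (−)-MIB [(2S)-3-exo-morpholinoisoborneol] (10 mol %), toluene, −20 → 0 °C; H2O quench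
Reagents that add atoms: divinylzinc C=C[Zn]C=C
Why: Amino-alcohol-catalysed vinylzinc addition (Noyori–Oppolzer type); the (−)-MIB–zinc complex is expected to deliver vinyl to the si face of the aldehyde, setting C6 (R) under catalyst control, and the hindered ketone, esters and acetal are inert to the organozinc.

Step 13
Reactants: 20 (3R,6S,7S,9R)-6-[(tert-butyldimethylsilyl)oxy]-9-hydroxy-1,1-dimethoxy-3,7-dimethyl-4-oxoundec-10-en-3-yl acetate; 21 2-(bromomethyl)acrylic acid
Product: 23 (3R,6S,7S,9R)-3-acetoxy-6-[(tert-butyldimethylsilyl)oxy]-1,1-dimethoxy-3,7-dimethyl-4-oxoundec-10-en-9-yl 2-(bromomethyl)acrylate, via 2-(bromomethyl)acryloyl chloride 22 (not isolated)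
Conditions: 21, (COCl)2, DMF (cat.), CH2Cl2, 0 °C → rt, evaporate; then 20, 2,6-lutidine, CH2Cl2, −20 → 0 °C
Reagents that add atoms: none
Why: Acylation through the acid chloride with a hindered, non-nucleophilic base avoids amine attack on the allylic bromide; C6 is not touched.

Step 14
Reactants: 23 (3R,6S,7S,9R)-3-acetoxy-6-[(tert-butyldimethylsilyl)oxy]-1,1-dimethoxy-3,7-dimethyl-4-oxoundec-10-en-9-yl 2-(bromomethyl)acrylate
Product: 24 (3R,6S,7S)-8-[(2R)-4-(bromomethyl)-5-oxo-2,5-dihydrofuran-2-yl]-6-[(tert-butyldimethylsilyl)oxy]-1,1-dimethoxy-3,7-dimethyl-4-oxooctan-3-yl acetate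
Conditions: second-generation Grubbs catalyst RuCl2(=CHPh)(PCy3)(H2IMes) (5 mol %), CH2Cl2 (5 mM), 40 °C
Reagents that add atoms: none
Why: Ring-closing metathesis between the vinyl group and the acrylate alkene closes the butenolide with loss of ethylene; the allylic bromide is tolerated by the ruthenium carbene.

Step 15
Reactants: 24 (3R,6S,7S)-8-[(2R)-4-(bromomethyl)-5-oxo-2,5-dihydrofuran-2-yl]-6-[(tert-butyldimethylsilyl)oxy]-1,1-dimethoxy-3,7-dimethyl-4-oxooctan-3-yl acetate
Product: 25 (3R,6S,7S)-8-[(2R)-4-(bromomethyl)-5-oxo-2,5-dihydrofuran-2-yl]-6-[(tert-butyldimethylsilyl)oxy]-3,7-dimethyl-1,4-dioxooctan-3-yl acetate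
Conditions: LiBF4, MeCN/H2O (98:2), rt; used crude
Reagents that add atoms: water O
Why: Mild Lewis-acid hydrolysis of the dimethyl acetal; near-neutral conditions keep the silyl ether, the allylic bromide and the base-sensitive β-acetoxy aldehyde intact.

Step 16
Reactants: 25 (3R,6S,7S)-8-[(2R)-4-(bromomethyl)-5-oxo-2,5-dihydrofuran-2-yl]-6-[(tert-butyldimethylsilyl)oxy]-3,7-dimethyl-1,4-dioxooctan-3-yl acetate
Product: 27 (3S,4S,6R,7R,8S,10R)-10-acetoxy-3-[(tert-butyldimethylsilyl)oxy]-8-hydroxy-1-oxogermacr-11(13)-en-12,6-olide, via dichlorochromium allyl intermediate 26 (not isolated)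
Conditions: CrCl2 (10 equiv), THF/DMF (4:1), rt, syringe-pump addition of 25 (final 2 mM); H2O work-up
Reagents that add atoms: none
Why: Proposed new method: CrCl2 inserts into the allylic C–Br bond and turns C7, the β-carbon of the unsaturated lactone and normally its acceptor site, into the nucleophilic γ-terminus of an allylchromium (a homoenolate-type donor) that adds to the C8 aldehyde carbon through a chair-like six-membered transition state; the ring-locked (E)-type allyl unit holds C6 pseudo-equatorial and the tethered C9 equatorial, so the bond forms on the butenolide face anti to the C5 chain (6,7-trans lactone, C7 as in the target) and gives the 7,8-anti carbinol (8S, the epimer wanted for the next step), while the double bond moves out to the exocyclic methylene; the closest known reactions are the intermolecular Zn- or Cr-mediated Barbier allylation of aldehydes with 3-(bromomethyl)furan-2(5H)-ones and CrCl2-mediated Nozaki–Hiyama closures of ω-formyl allylic bromides to 10-membered germacrane rings.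

Step 17
Reactants: 27 (3S,4S,6R,7R,8S,10R)-10-acetoxy-3-[(tert-butyldimethylsilyl)oxy]-8-hydroxy-1-oxogermacr-11(13)-en-12,6-olide; 28 angelic acid [(Z)-2-methylbut-2-enoic acid]
Product: 29 (3S,4S,6R,7S,8R,10R)-10-acetoxy-8-(angeloyloxy)-3-[(tert-butyldimethylsilyl)oxy]-1-oxogermacr-11(13)-en-12,6-olide
Conditions: PPh3, DIAD, toluene, 0 °C → rt
Reagents that add atoms: none
Why: Mitsunobu esterification; SN2 displacement of the activated C8 oxygen by angelate inverts C8 to R and installs the (Z)-ester without base that would isomerise it to tiglate.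

Step 18
Reactants: 29 (3S,4S,6R,7S,8R,10R)-10-acetoxy-8-(angeloyloxy)-3-[(tert-butyldimethylsilyl)oxy]-1-oxogermacr-11(13)-en-12,6-olide
Product: 30 (3S,4S,6R,7S,8R,10R)-10-acetoxy-8-(angeloyloxy)-3-hydroxy-1-oxogermacr-11(13)-en-12,6-olide (CNP0141210.1)
Conditions: HF·pyridine, pyridine, THF, 0 °C → rt
Reagents that add atoms: none
Why: Buffered fluoride desilylation frees the C3 hydroxyl and leaves the acetate, angelate, β-hydroxy ketone and methylene lactone untouched.

**Compound list**
1 | (S)-lactic acid | C[C@H](O)C(=O)O | starting material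
2 | pivalaldehyde | CC(C)(C)C=O | starting material
3 | (2S,5S)-2-tert-butyl-5-methyl-1,3-dioxolan-4-one | C[C@@H]1O[C@@H](OC1=O)C(C)(C)C | intermediate
4 | allyl bromide | C=CCBr | starting material
5 | lithium (2S)-2-tert-butyl-5-methyl-1,3-dioxol-4-olate | CC1=C([O-])O[C@H](O1)C(C)(C)C.[Li+] | intermediate
6 | (2S,5R)-5-allyl-2-tert-butyl-5-methyl-1,3-dioxolan-4-one | C[C@]1(CC=C)O[C@@H](OC1=O)C(C)(C)C | intermediate
7 | (R)-3-hydroxy-3-methylhex-5-en-2-one | CC(=O)[C@](C)(O)CC=C | intermediate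
8 | (R)-3-methyl-2-oxohex-5-en-3-yl acetate | CC(=O)[C@](C)(OC(C)=O)CC=C | intermediate
9 | (R)-3-methyl-2,5-dioxopentan-3-yl acetate | CC(=O)[C@](C)(OC(C)=O)CC=O | intermediate
10 | (R)-5,5-dimethoxy-3-methyl-2-oxopentan-3-yl acetate | CC(=O)[C@](C)(OC(C)=O)CC(OC)OC | intermediate
11 | (R)-4-benzyl-3-propionyloxazolidin-2-one | CCC(=O)N1[C@H](Cc2ccccc2)COC1=O | starting material
12 | sodium (Z)-1-[(R)-4-benzyl-2-oxooxazolidin-3-yl]prop-1-en-1-olate | C/C=C(\[O-])N1[C@H](Cc2ccccc2)COC1=O.[Na+] | intermediate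
13 | (R)-4-benzyl-3-[(S)-2-methylpent-4-enoyl]oxazolidin-2-one | C=CC[C@H](C)C(=O)N1[C@H](Cc2ccccc2)COC1=O | intermediate
14 | (S)-2-methylpent-4-en-1-ol | C=CC[C@H](C)CO | intermediate
15 | (S)-2-methylpent-4-enal | C=CC[C@H](C)C=O | intermediate
16 | (3R)-3-acetoxy-5,5-dimethoxy-3-methylpent-1-en-2-yl (+)-diisopinocampheylborinate (boron enolate of 10) | C=C(OB([C@H]1C[C@H]2C[C@@H]([C@@H]1C)C2(C)C)[C@H]1C[C@H]2C[C@@H]([C@@H]1C)C2(C)C)[C@](C)(OC(C)=O)CC(OC)OC | intermediate
17 | (3R,6S,7S)-6-hydroxy-1,1-dimethoxy-3,7-dimethyl-4-oxodec-9-en-3-yl acetate | C=CC[C@H](C)[C@@H](O)CC(=O)[C@](C)(OC(C)=O)CC(OC)OC | intermediate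
18 | (3R,6S,7S)-6-[(tert-butyldimethylsilyl)oxy]-1,1-dimethoxy-3,7-dimethyl-4-oxodec-9-en-3-yl acetate | C=CC[C@H](C)[C@@H](O[Si](C)(C)C(C)(C)C)CC(=O)[C@](C)(OC(C)=O)CC(OC)OC | intermediate
19 | (3R,6S,7S)-6-[(tert-butyldimethylsilyl)oxy]-1,1-dimethoxy-3,7-dimethyl-4,9-dioxononan-3-yl acetate | O=CC[C@H](C)[C@@H](O[Si](C)(C)C(C)(C)C)CC(=O)[C@](C)(OC(C)=O)CC(OC)OC | intermediate
20 | (3R,6S,7S,9R)-6-[(tert-butyldimethylsilyl)oxy]-9-hydroxy-1,1-dimethoxy-3,7-dimethyl-4-oxoundec-10-en-3-yl acetate | O[C@@H](C=C)C[C@H](C)[C@@H](O[Si](C)(C)C(C)(C)C)CC(=O)[C@](C)(OC(C)=O)CC(OC)OC | intermediate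
21 | 2-(bromomethyl)acrylic acid | C=C(CBr)C(=O)O | starting material
22 | 2-(bromomethyl)acryloyl chloride | C=C(CBr)C(=O)Cl | intermediate
23 | (3R,6S,7S,9R)-3-acetoxy-6-[(tert-butyldimethylsilyl)oxy]-1,1-dimethoxy-3,7-dimethyl-4-oxoundec-10-en-9-yl 2-(bromomethyl)acrylate | C=C(CBr)C(=O)O[C@@H](C=C)C[C@H](C)[C@@H](O[Si](C)(C)C(C)(C)C)CC(=O)[C@](C)(OC(C)=O)CC(OC)OC | intermediate
24 | (3R,6S,7S)-8-[(2R)-4-(bromomethyl)-5-oxo-2,5-dihydrofuran-2-yl]-6-[(tert-butyldimethylsilyl)oxy]-1,1-dimethoxy-3,7-dimethyl-4-oxooctan-3-yl acetate | BrCC1=C[C@@H](C[C@H](C)[C@@H](O[Si](C)(C)C(C)(C)C)CC(=O)[C@](C)(OC(C)=O)CC(OC)OC)OC1=O | intermediate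
25 | (3R,6S,7S)-8-[(2R)-4-(bromomethyl)-5-oxo-2,5-dihydrofuran-2-yl]-6-[(tert-butyldimethylsilyl)oxy]-3,7-dimethyl-1,4-dioxooctan-3-yl acetate | BrCC1=C[C@@H](C[C@H](C)[C@@H](O[Si](C)(C)C(C)(C)C)CC(=O)[C@](C)(OC(C)=O)CC=O)OC1=O | intermediate
26 | dichlorochromium allyl intermediate from 25 (CrCl2 unit on the exocyclic CH2 of the butenolide) | Cl[Cr](Cl)CC1=C[C@@H](C[C@H](C)[C@@H](O[Si](C)(C)C(C)(C)C)CC(=O)[C@](C)(OC(C)=O)CC=O)OC1=O | intermediate
27 | (3S,4S,6R,7R,8S,10R)-10-acetoxy-3-[(tert-butyldimethylsilyl)oxy]-8-hydroxy-1-oxogermacr-11(13)-en-12,6-olide (6,7-trans lactone, C8 epimeric to the target) | C=C1C(=O)O[C@@H]2C[C@H](C)[C@@H](O[Si](C)(C)C(C)(C)C)CC(=O)[C@](C)(OC(C)=O)C[C@H](O)[C@@H]12 | intermediate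
28 | angelic acid, (Z)-2-methylbut-2-enoic acid | C/C=C(/C)C(=O)O | starting material
29 | (3S,4S,6R,7S,8R,10R)-10-acetoxy-8-(angeloyloxy)-3-[(tert-butyldimethylsilyl)oxy]-1-oxogermacr-11(13)-en-12,6-olide | C=C1C(=O)O[C@@H]2C[C@H](C)[C@@H](O[Si](C)(C)C(C)(C)C)CC(=O)[C@](C)(OC(C)=O)C[C@@H](OC(=O)/C(C)=C\C)[C@@H]12 | intermediate
30 | (3S,4S,6R,7S,8R,10R)-10-acetoxy-8-(angeloyloxy)-3-hydroxy-1-oxogermacr-11(13)-en-12,6-olide (CNP0141210.1) | C=C1C(=O)O[C@@H]2C[C@H](C)[C@@H](O)CC(=O)[C@](C)(OC(C)=O)C[C@@H](OC(=O)/C(C)=C\C)[C@@H]12 | target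

**Step count and risks**

Total: 18 steps. Longest linear sequence: 15 steps (steps 1–5 and 9–18); steps 6–8 form the short second branch.

The three steps most likely to fail:

Step 16 (ring closure). Risks are oligomerisation, simple reduction of the bromide, lactone opening by 1,4-elimination from 26, and a facial outcome other than the one argued.

Step 17 (Mitsunobu at C8). The alcohol is hindered, can eliminate, can sit partly as a hemiketal with the C1 ketone, and PPh3 could isomerise the angelate. The fallback sets out from 27 and separates activation from displacement. Mesylation (MsCl, Et3N, CH2Cl2, −20 °C) gives the C8 mesylate F1. Displacement with cesium angelate (from 28 and Cs2CO3) and 18-crown-6 in toluene at 70 °C gives the inverted ester and comes back at 29.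

Step 3 (MeLi on the dioxolanone). If the hemiketal collapses early, the ketone is over-alkylated. The fallback sets out from 6 and goes through an amide that stops cleanly at the ketone. Aminolysis with MeNH(OMe)·HCl and iPrMgCl in THF at −20 → 0 °C gives the Weinreb amide F2 with loss of pivalaldehyde. MeMgBr (3 equiv) in THF at 0 °C then gives the methyl ketone and comes back at 7.

**Further compounds**
F1 | step 17 | C8 methanesulfonate of 27 | C=C1C(=O)O[C@@H]2C[C@H](C)[C@@H](O[Si](C)(C)C(C)(C)C)CC(=O)[C@](C)(OC(C)=O)C[C@H](OS(C)(=O)=O)[C@@H]12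
F2 | step 3 | (R)-2-hydroxy-N-methoxy-N,2-dimethylpent-4-enamide | CON(C)C(=O)[C@](C)(O)CC=C
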